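## Retrosynthetic overview

1. The last bond made is the CH2 bridge between C3 of the two 4-hydroxy-2-pyranones (Mannich, then Michael), which splits the target into tetralone monomer 19 and naphthalene monomer 20.
2. 20 is the dehydrated, aromatised form of the same tetralone skeleton, so one racemic tetralone–pyranone 16 feeds both halves: after resolution the (3R,4R) enantiomer gives 19 and the (3S,4S) enantiomer gives achiral 20.
3. Key disconnection: the C4(sp3)–C6(pyranone) bond, formed by a radical benzylic C–H coupling (NiBr2(dme), Ir[dF(CF3)ppy]2(dtbbpy)PF6, blue light) of tetralone 10 with chloropyranone 15; the C4 radical is quenched trans to the C3 hydroxyl.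
4. Tetralone 10 comes from a 6-enolexo aldol of a 1,5-diketone (Sonogashira coupling, alkyne hydration); the 1,2,3-substituted arene from ortho-lithiation of 3-bromophenol MOM ether; the pyranone from two molecules of malonyl dichloride.
5. Ring order: benzene ring (bought), tetralone ring (step 4), pyranone ring (step 5, separate branch), naphthalene ring of the second half (step 10); the pyranones are bridged last.

Assumption: racemates are written as the 1:1 pair of enantiomer SMILES joined by a dot; the absolute configuration of 17 is assigned after step 8 by ECD and by the optical rotation of 19.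

## Route

Step 1
Reactants: 1 3-bromophenol
Product: 2 1-bromo-3-(methoxymethoxy)benzene
Conditions: NaH, THF, 0 °C; then MOMCl, 0 °C → rt
Reagents that add atoms: chloromethyl methyl ether (MOMCl), COCCl
Why: Williamson-type O-alkylation of the phenoxide (MOM protection) gives the acetal that directs the next lithiation and masks the phenol during the radical step.

Step 2
Reactants: 2 1-bromo-3-(methoxymethoxy)benzene; 3 N-methoxy-N-methylacetamide
Product: 6 1-[2-bromo-6-(methoxymethoxy)phenyl]ethan-1-one, via aryllithium 4 (not isolated), via lithium hemiaminal alkoxide 5 (not isolated)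
Conditions: LiN(iPr)2, THF, −78 °C; then 3, −78 → −40 °C; H2O
Reagents that add atoms: none
Why: Directed ortho-metalation removes the most acidic hydrogen, flanked by OMOM and Br, at −78 °C without benzyne formation, and the Weinreb ketone synthesis stops at the chelated adduct, so only the methyl ketone forms.

Step 3
Reactants: 6 1-[2-bromo-6-(methoxymethoxy)phenyl]ethan-1-one; 7 ethynylbenzene
Product: 8 1-[2-(methoxymethoxy)-6-(phenylethynyl)phenyl]ethan-1-one
Conditions: PdCl2(PPh3)2 (2 mol %), CuI (4 mol %), Et3N, 60 °C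
Reagents that add atoms: none
Why: Sonogashira coupling of an aryl bromide activated by its ortho acyl group.

Step 4
Reactants: 8 1-[2-(methoxymethoxy)-6-(phenylethynyl)phenyl]ethan-1-one
Product: 10 rac-3-hydroxy-8-(methoxymethoxy)-3-phenyl-3,4-dihydronaphthalen-1(2H)-one, via 1,5-diketone 9 (not isolated)
Conditions: Ph3PAuNTf2 (2 mol %), 1,4-dioxane/H2O, 50 °C; then K2CO3 (0.5 equiv), MeOH, 0 °C
Reagents that add atoms: water, O
Why: Carbonyl-assisted alkyne hydration catalysed by Ph3PAuNTf2 (6-endo attack of the acetyl oxygen, isobenzopyrylium, opening by water) puts the new ketone only on the phenyl-bearing carbon, and carbonate in methanol then effects the 6-enolexo intramolecular ketone–ketone aldol addition at 0 °C without dehydration; C3 is formed as a racemate and sorted out in step 8.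

Step 5
Reactants: 11 malonyl dichloride
Product: 14 6-chloro-4-hydroxy-2H-pyran-2-one, via pyranone acid chloride 12 (not isolated), via pyranone carboxylic acid 13 (not isolated)
Conditions: neat, 20 °C, 3 d; then H2O, 1,4-dioxane, 60 °C
Reagents that add atoms: malonyl dichloride (second molecule), O=C(Cl)CC(=O)Cl; water, O
Why: Self-condensation of two molecules of malonyl dichloride (C-acylation, then O-acylation and ring closure, loss of two HCl) gives the 2-pyranone acid chloride, and hydrolysis by water followed by decarboxylation of the vinylogous β-keto acid (the oxygen from water leaves in the CO2) gives the 6-chloro-4-hydroxy-2-pyranone.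

Step 6
Reactants: 14 6-chloro-4-hydroxy-2H-pyran-2-one
Product: 15 6-chloro-4-(methoxymethoxy)-2H-pyran-2-one
Conditions: MOMCl, iPr2NEt, CH2Cl2, 0 °C
Reagents that add atoms: chloromethyl methyl ether (MOMCl), COCCl
Why: O-alkylation of the vinylogous acid removes the acidic, C3-nucleophilic enol that would self-condense with the C6–Cl electrophile and slow oxidative addition.

Step 7
Reactants: 10 rac-3-hydroxy-8-(methoxymethoxy)-3-phenyl-3,4-dihydronaphthalen-1(2H)-one; 15 6-chloro-4-(methoxymethoxy)-2H-pyran-2-one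
Product: 16 rac-(3R,4R)-3-hydroxy-8-(methoxymethoxy)-4-[4-(methoxymethoxy)-2-oxo-2H-pyran-6-yl]-3-phenyl-3,4-dihydronaphthalen-1(2H)-one
Conditions: NiBr2(dme) (10 mol %), 4,4'-di-tert-butyl-2,2'-bipyridine (12 mol %), Ir[dF(CF3)ppy]2(dtbbpy)PF6 (2 mol %), Bu4NBr (20 mol %), K2HPO4, MeCN/PhCF3, blue LEDs, 25 °C
Reagents that add atoms: none
Why: Proposed new method: benzylic C–H pyranonylation with the tetralone as limiting reagent – zerovalent nickel inserts into the C6–Cl bond of 15, light-driven homolysis of a Ni–Br bond releases a bromine atom that abstracts the weakest hydrogen (benzylic C4–H; the α-keto CH2, the O–H and the acetal C–H are stronger or polarity-mismatched), the planar C4 radical is captured by divalent nickel, and reductive elimination from trivalent nickel places the pyranone anti to the pseudo-axial C3–OH (phenyl pseudo-equatorial), that is trans to OH and cis to phenyl as in the target, which is also the more stable epimer reachable by reversible hydrogen-atom transfer at the product C4–H; closest known reaction type: benzylic C(sp3)–H arylation of alkylarenes with aryl bromides under the same dual NiBr2(dme)/photoredox catalysis.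

Step 8
Reactants: 16 rac-(3R,4R)-3-hydroxy-8-(methoxymethoxy)-4-[4-(methoxymethoxy)-2-oxo-2H-pyran-6-yl]-3-phenyl-3,4-dihydronaphthalen-1(2H)-one
Product: 17 (3R,4R)-3-hydroxy-8-(methoxymethoxy)-4-[4-(methoxymethoxy)-2-oxo-2H-pyran-6-yl]-3-phenyl-3,4-dihydronaphthalen-1(2H)-one; 18 (3S,4S)-3-hydroxy-8-(methoxymethoxy)-4-[4-(methoxymethoxy)-2-oxo-2H-pyran-6-yl]-3-phenyl-3,4-dihydronaphthalen-1(2H)-one (other enantiomer, kept for step 10)
Conditions: preparative chiral SFC, amylose tris(3,5-dimethylphenylcarbamate) phase, CO2/MeOH, 35 °C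
Reagents that add atoms: none
Why: Resolution of enantiomers by chiral chromatography fixes the absolute configuration (3R,4R) of 17 and wastes nothing, because enantiomer 18 is the feed for the achiral naphthalene half.

Step 9
Reactants: 17 (3R,4R)-3-hydroxy-8-(methoxymethoxy)-4-[4-(methoxymethoxy)-2-oxo-2H-pyran-6-yl]-3-phenyl-3,4-dihydronaphthalen-1(2H)-one
Product: 19 (3R,4R)-3,8-dihydroxy-4-(4-hydroxy-2-oxo-2H-pyran-6-yl)-3-phenyl-3,4-dihydronaphthalen-1(2H)-one
Conditions: ZnBr2, n-PrSH, CH2Cl2, 0 °C, 10 min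
Reagents that add atoms: none
Why: Lewis-acid-assisted transacetalisation of both MOM acetals to the thiol (MOM cleavage) is fast and non-protic, so the tertiary β-hydroxy ketone neither dehydrates nor undergoes retro-aldol, the thiol traps the formaldehyde equivalent that would otherwise bridge two pyranones, and C3 and C4 are untouched.

Step 10
Reactants: 18 (3S,4S)-3-hydroxy-8-(methoxymethoxy)-4-[4-(methoxymethoxy)-2-oxo-2H-pyran-6-yl]-3-phenyl-3,4-dihydronaphthalen-1(2H)-one
Product: 20 6-(4,5-dihydroxy-2-phenylnaphthalen-1-yl)-4-hydroxy-2H-pyran-2-one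
Conditions: n-PrSH, CF3CO2H/CH2Cl2 (1:3), 0 → 40 °C
Reagents that add atoms: none
Why: Acidolysis of both MOM acetals (thiol as scavenger) and acid-catalysed dehydration of the tertiary benzylic β-hydroxy ketone (E1/E1cB), followed by tautomerisation to the 1-naphthol, is driven by aromatisation and erases both stereocenters, so the unwanted enantiomer is fully used.

Step 11
Reactants: 19 (3R,4R)-3,8-dihydroxy-4-(4-hydroxy-2-oxo-2H-pyran-6-yl)-3-phenyl-3,4-dihydronaphthalen-1(2H)-one; 20 6-(4,5-dihydroxy-2-phenylnaphthalen-1-yl)-4-hydroxy-2H-pyran-2-one; 21 N,N-dimethylmethyleneiminium iodide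
Product: 24 wailupemycin I, (3R,4R)-4-[3-({6-(4,5-dihydroxy-2-phenylnaphthalen-1-yl)-4-hydroxy-2-oxo-2H-pyran-3-yl}methyl)-4-hydroxy-2-oxo-2H-pyran-6-yl]-3,8-dihydroxy-3-phenyl-3,4-dihydronaphthalen-1(2H)-one, via Mannich base 22 (not isolated), via methylidene pyrandione 23 (not isolated)
Conditions: 19, 21, CH3CO2Na, MeCN, 0 °C → rt; then 20, 50 °C
Reagents that add atoms: none
Why: Mannich reaction at the most nucleophilic carbon of 19 (pyranone C3), thermal loss of dimethylamine to the 3-methylidene-pyran-2,4-dione and Michael addition of the pyranone enol of 20 (more acidic and more C-nucleophilic than its naphthols) build the unsymmetrical methylene bridge in a fixed order, and no stereocenter is touched.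

## Compound list

1 | 3-bromophenol | Oc1cccc(Br)c1 | starting material
2 | 1-bromo-3-(methoxymethoxy)benzene | COCOc1cccc(Br)c1 | intermediate
3 | N-methoxy-N-methylacetamide | CC(=O)N(C)OC | starting material
4 | [2-bromo-6-(methoxymethoxy)phenyl]lithium | [Li]c1c(Br)cccc1OCOC | intermediate
5 | lithium 1-[2-bromo-6-(methoxymethoxy)phenyl]-1-[methoxy(methyl)amino]ethan-1-olate | [Li+].[O-]C(C)(N(C)OC)c1c(Br)cccc1OCOC | intermediate
6 | 1-[2-bromo-6-(methoxymethoxy)phenyl]ethan-1-one | CC(=O)c1c(Br)cccc1OCOC | intermediate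
7 | ethynylbenzene | C#Cc1ccccc1 | starting material
8 | 1-[2-(methoxymethoxy)-6-(phenylethynyl)phenyl]ethan-1-one | CC(=O)c1c(OCOC)cccc1C#Cc1ccccc1 | intermediate
9 | 2-[2-acetyl-3-(methoxymethoxy)phenyl]-1-phenylethan-1-one | CC(=O)c1c(OCOC)cccc1CC(=O)c1ccccc1 | intermediate
10 | rac-3-hydroxy-8-(methoxymethoxy)-3-phenyl-3,4-dihydronaphthalen-1(2H)-one | O=C1C[C@](O)(c2ccccc2)Cc2cccc(OCOC)c21.O=C1C[C@@](O)(c2ccccc2)Cc2cccc(OCOC)c21 | intermediate
11 | malonyl dichloride | O=C(Cl)CC(=O)Cl | starting material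
12 | 6-chloro-4-hydroxy-2-oxo-2H-pyran-3-carbonyl chloride | O=C(Cl)c1c(O)cc(Cl)oc1=O | intermediate
13 | 6-chloro-4-hydroxy-2-oxo-2H-pyran-3-carboxylic acid | O=C(O)c1c(O)cc(Cl)oc1=O | intermediate
14 | 6-chloro-4-hydroxy-2H-pyran-2-one | O=c1cc(O)cc(Cl)o1 | intermediate
15 | 6-chloro-4-(methoxymethoxy)-2H-pyran-2-one | COCOc1cc(Cl)oc(=O)c1 | intermediate
16 | rac-(3R,4R)-3-hydroxy-8-(methoxymethoxy)-4-[4-(methoxymethoxy)-2-oxo-2H-pyran-6-yl]-3-phenyl-3,4-dihydronaphthalen-1(2H)-one | O=C1C[C@](O)(c2ccccc2)[C@H](c2cc(OCOC)cc(=O)o2)c2cccc(OCOC)c21.O=C1C[C@@](O)(c2ccccc2)[C@@H](c2cc(OCOC)cc(=O)o2)c2cccc(OCOC)c21 | intermediate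
17 | (3R,4R)-3-hydroxy-8-(methoxymethoxy)-4-[4-(methoxymethoxy)-2-oxo-2H-pyran-6-yl]-3-phenyl-3,4-dihydronaphthalen-1(2H)-one | O=C1C[C@](O)(c2ccccc2)[C@H](c2cc(OCOC)cc(=O)o2)c2cccc(OCOC)c21 | intermediate
18 | (3S,4S)-3-hydroxy-8-(methoxymethoxy)-4-[4-(methoxymethoxy)-2-oxo-2H-pyran-6-yl]-3-phenyl-3,4-dihydronaphthalen-1(2H)-one | O=C1C[C@@](O)(c2ccccc2)[C@@H](c2cc(OCOC)cc(=O)o2)c2cccc(OCOC)c21 | intermediate
19 | (3R,4R)-3,8-dihydroxy-4-(4-hydroxy-2-oxo-2H-pyran-6-yl)-3-phenyl-3,4-dihydronaphthalen-1(2H)-one | O=C1C[C@](O)(c2ccccc2)[C@H](c2cc(O)cc(=O)o2)c2cccc(O)c21 | intermediate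
20 | 6-(4,5-dihydroxy-2-phenylnaphthalen-1-yl)-4-hydroxy-2H-pyran-2-one | O=c1cc(O)cc(-c2c(-c3ccccc3)cc(O)c3c(O)cccc23)o1 | intermediate
21 | N,N-dimethylmethyleneiminium iodide | C=[N+](C)C.[I-] | starting material
22 | (3R,4R)-4-{3-[(dimethylamino)methyl]-4-hydroxy-2-oxo-2H-pyran-6-yl}-3,8-dihydroxy-3-phenyl-3,4-dihydronaphthalen-1(2H)-one | O=C1C[C@](O)(c2ccccc2)[C@H](c2cc(O)c(CN(C)C)c(=O)o2)c2cccc(O)c21 | intermediate
23 | (3R,4R)-3,8-dihydroxy-4-(3-methylidene-2,4-dioxo-3,4-dihydro-2H-pyran-6-yl)-3-phenyl-3,4-dihydronaphthalen-1(2H)-one | O=C1C[C@](O)(c2ccccc2)[C@H](C2=CC(=O)C(=C)C(=O)O2)c2cccc(O)c21 | intermediate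
24 | wailupemycin I, (3R,4R)-4-[3-({6-(4,5-dihydroxy-2-phenylnaphthalen-1-yl)-4-hydroxy-2-oxo-2H-pyran-3-yl}methyl)-4-hydroxy-2-oxo-2H-pyran-6-yl]-3,8-dihydroxy-3-phenyl-3,4-dihydronaphthalen-1(2H)-one | O=C1C[C@](O)(c2ccccc2)[C@H](c2cc(O)c(Cc3c(O)cc(-c4c(-c5ccccc5)cc(O)c5c(O)cccc45)oc3=O)c(=O)o2)c2cccc(O)c21 | target

## Step count and risks

Total step count: 11.
Longest linear sequence: 8 steps (1, 2, 3, 4, 7, 8, 9, 11; the branch through step 10 is equally long).

The three steps most likely to fail:

**Step 7 (radical C–H pyranonylation).** The risks are unselective hydrogen abstraction (acetal C–H of the MOM groups), ring opening of the tertiary alcohol by β-scission if its O–H is oxidised, low conversion with the tetralone as limiting reagent, and a poor trans/cis ratio. The fallback sets out from 10 and makes the radical from a carbon–halogen bond instead of a C–H bond. Light-initiated benzylic bromination of 10 (N-bromosuccinimide, PhCF3, 25 °C) gives 4-bromo-3-hydroxy-8-(methoxymethoxy)-3-phenyl-3,4-dihydronaphthalen-1(2H)-one F1 as a mixture of diastereomers. Reductive cross-electrophile coupling of this bromide with 15 (NiCl2(dme), 4,4'-di-tert-butyl-2,2'-bipyridine, Zn, DMA, 25 °C) passes through the same C4 radical and the same nickel capture, and comes back to the route at 16.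

**Step 4 (hydration and aldol).** The more acidic benzylic CH2 of diketone 9 can divert the base, and the aldol product can dehydrate to the naphthol. The fallback sets out from 8 and generates the C2 enolate regiospecifically under neutral conditions. Enolate bromination of 8 (LiN(SiMe3)2, THF, −78 °C; then N-bromosuccinimide) gives 2-bromo-1-[2-(methoxymethoxy)-6-(phenylethynyl)phenyl]ethan-1-one F2. The same hydration (Ph3PAuNTf2, 1,4-dioxane/H2O, 50 °C) gives 2-[2-(bromoacetyl)-3-(methoxymethoxy)phenyl]-1-phenylethan-1-one F3. SmI2 (THF, −78 °C) then forms the samarium enolate, which closes the ring in a Reformatsky-type aldol and comes back to the route at 10.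

**Step 11 (methylene bridge).** The bridge can scramble by retro-Michael exchange to the two symmetrical dimers, and the electron-rich naphthalenediol of 20 can compete as a nucleophile. The fallback sets out from 19 and builds the bridge one oxidation level higher. 19 and N,N-dimethylformamide dimethyl acetal (CH2Cl2, 25 °C) give the enaminone (3R,4R)-4-{3-[(dimethylamino)methylidene]-2,4-dioxo-3,4-dihydro-2H-pyran-6-yl}-3,8-dihydroxy-3-phenyl-3,4-dihydronaphthalen-1(2H)-one F4, which cannot dimerise. Addition–elimination with 20 in acetic acid gives the methine-bridged bis-pyranone (3R,4R)-4-[3-({6-(4,5-dihydroxy-2-phenylnaphthalen-1-yl)-4-hydroxy-2-oxo-2H-pyran-3-yl}methylidene)-2,4-dioxo-3,4-dihydro-2H-pyran-6-yl]-3,8-dihydroxy-3-phenyl-3,4-dihydronaphthalen-1(2H)-one F5. Conjugate reduction with Hantzsch ester (diethyl 2,6-dimethyl-1,4-dihydropyridine-3,5-dicarboxylate, 40 °C) comes back to the route at 24.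

Further compounds

F1 | step 7 | 4-bromo-3-hydroxy-8-(methoxymethoxy)-3-phenyl-3,4-dihydronaphthalen-1(2H)-one | O=C1CC(O)(c2ccccc2)C(Br)c2cccc(OCOC)c21
F2 | step 4 | 2-bromo-1-[2-(methoxymethoxy)-6-(phenylethynyl)phenyl]ethan-1-one | BrCC(=O)c1c(OCOC)cccc1C#Cc1ccccc1
F3 | step 4 | 2-[2-(bromoacetyl)-3-(methoxymethoxy)phenyl]-1-phenylethan-1-one | BrCC(=O)c1c(OCOC)cccc1CC(=O)c1ccccc1
F4 | step 11 | (3R,4R)-4-{3-[(dimethylamino)methylidene]-2,4-dioxo-3,4-dihydro-2H-pyran-6-yl}-3,8-dihydroxy-3-phenyl-3,4-dihydronaphthalen-1(2H)-one | O=C1C[C@](O)(c2ccccc2)[C@H](C2=CC(=O)C(=CN(C)C)C(=O)O2)c2cccc(O)c21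
F5 | step 11 | (3R,4R)-4-[3-({6-(4,5-dihydroxy-2-phenylnaphthalen-1-yl)-4-hydroxy-2-oxo-2H-pyran-3-yl}methylidene)-2,4-dioxo-3,4-dihydro-2H-pyran-6-yl]-3,8-dihydroxy-3-phenyl-3,4-dihydronaphthalen-1(2H)-one | O=C1C[C@](O)(c2ccccc2)[C@H](C2=CC(=O)C(=Cc3c(O)cc(-c4c(-c5ccccc5)cc(O)c5c(O)cccc45)oc3=O)C(=O)O2)c2cccc(O)c21
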